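**Assumption:** the three aromatic building blocks are taken as catalogue items, and the facial sense of the chiral scandium catalyst in step 2 is untested on this substrate. The ligand antipode (from L- or D-pipecolic acid) that leads to 5 is assigned by a test reaction.

## Retrosynthetic overview

1. Target ⇐ global O-debenzylation of its 7,3',4'-tri-O-benzyl ether.
2. C4–aryl bond ⇐ substrate-controlled SN1 Friedel–Crafts reaction of a tri-O-benzyl flavan-3,4-diol with 2-methoxyresorcinol, entering trans to the 3-OH; the diol ⇐ hydride reduction of the flavanon-3-ol.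
3. Key disconnection: O1–C2 and C3–O of ring C ⇐ one-flask enantioselective epoxidation and 6-endo phenol opening of an unprotected 2'-hydroxychalcone; this sets C2 and C3 and all absolute configuration.
4. Chalcone ⇐ Claisen–Schmidt condensation of two benzyl-protected aromatics.
5. Ring order: rings A and B are bought; ring C (pyran) is closed by C–O bond formation in step 2; the fourth aryl ring is attached in step 4.

## Route

**Step 1**
Reactants: 1 1-[4-(benzyloxy)-2-hydroxyphenyl]ethan-1-one; 2 3,4-bis(benzyloxy)benzaldehyde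
Product: 3 (E)-1-[4-(benzyloxy)-2-hydroxyphenyl]-3-[3,4-bis(benzyloxy)phenyl]prop-2-en-1-one
Conditions: KOH (3 equiv), EtOH/THF 2:1, 25 °C, 36 h; then 1 M HCl to pH 3
Reagents that add atoms: none
Why: Claisen–Schmidt (crossed aldol) condensation, in which the acetophenone enolate adds to the non-enolisable aldehyde and E1cB dehydration gives only the conjugated E-enone; no stereocentre is formed, and without a 6'-substituent the open chalcone rather than the flavanone is obtained on acidification.

**Step 2**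
Reactants: 3 (E)-1-[4-(benzyloxy)-2-hydroxyphenyl]-3-[3,4-bis(benzyloxy)phenyl]prop-2-en-1-one
Product: 5 (2R,3R)-7-(benzyloxy)-2-[3,4-bis(benzyloxy)phenyl]-3-hydroxy-2,3-dihydro-4H-chromen-4-one, via (2R,3S)-epoxychalcone 4 (not isolated)
Conditions: Sc(OTf)3 (10 mol%), chiral N,N'-dioxide PiPr2 (11 mol%, the antipode that furnishes (2R,3R)-5; the bis-N-oxide of 1,3-bis[2-{(2,6-diisopropylphenyl)carbamoyl}piperidin-1-yl]propane), 30% aq H2O2 (1.3 equiv), THF, 0 °C, 16 h; then 35 °C, 4 h
Reagents that add atoms: hydrogen peroxide, OO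
Why: Proposed new method: an enantioselective Algar–Flynn–Oyamada-type oxidative cyclisation run under Lewis-acidic instead of basic conditions, in which the 2'-OH/C=O pair chelates the chiral N,N'-dioxide–Sc(OTf)3 complex (trivalent scandium) so that the enone is activated and one face is shielded, H2O2 adds conjugately and closes to the (2R,3S)-epoxide 4 (Weitz–Scheffer manifold, sets C3), and the same Lewis acid then polarises the benzylic C–O bond (stabilised by the para-benzyloxy group of ring B) so that the pendant phenol opens it 6-endo with inversion, setting C2 trans to C3; the base-free medium should shut down the flavonol and aurone pathways of the classical reaction; the closest known chemistry is chiral N,N'-dioxide–scandium epoxidation of simple enones with aqueous H2O2 and acid-induced cyclisation of pre-formed epoxides of O-protected 2'-hydroxychalcones, but neither an asymmetric epoxidation of a free 2'-hydroxychalcone nor the merged catalytic cascade has been shown.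

**Step 3**
Reactants: 5 (2R,3R)-7-(benzyloxy)-2-[3,4-bis(benzyloxy)phenyl]-3-hydroxy-2,3-dihydro-4H-chromen-4-one
Product: 6 (2R,3S,4R)-7-(benzyloxy)-2-[3,4-bis(benzyloxy)phenyl]-3,4-dihydro-2H-chromene-3,4-diol
Conditions: NaBH4 (1.5 equiv), THF/EtOH 1:1, 0 °C, 1 h; aq NH4Cl
Reagents that add atoms: none
Why: Diastereoselective borohydride 1,2-reduction, in which axial hydride delivery to the C4 ketone of the half-chair (2-aryl and 3-OH equatorial) gives the equatorial 4-OH, i.e. the 2,3-trans-3,4-trans diol; C2 and C3 are untouched at 0 °C, and the C4 configuration is erased in the next step in any case.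

**Step 4**
Reactants: 6 (2R,3S,4R)-7-(benzyloxy)-2-[3,4-bis(benzyloxy)phenyl]-3,4-dihydro-2H-chromene-3,4-diol; 7 2-methoxybenzene-1,3-diol (2-methoxyresorcinol)
Product: 9 (2R,3S,4R)-7-(benzyloxy)-2-[3,4-bis(benzyloxy)phenyl]-4-(2,4-dihydroxy-3-methoxyphenyl)-3,4-dihydro-2H-chromen-3-ol, via C4 benzylic cation 8 (not isolated)
Conditions: 7 (5 equiv), TsOH·H2O (10 mol%), MeCN/CH2Cl2 3:1, 0 → 25 °C
Reagents that add atoms: none
Why: Brønsted-acid-catalysed SN1 Friedel–Crafts alkylation (the flavan-3,4-diol/phenol condensation used for condensed-tannin models), in which loss of water gives cation 8 stabilised by O1 and the 7-benzyloxy group, and the most nucleophilic ring carbon of 7 (ortho to one OH, para to the other) attacks anti to the neighbouring 3-OH so the new aryl group ends up trans (4R, all-equatorial); the 3,4-trans adduct is expected to predominate rather than form exclusively, and the excess of 7 suppresses double alkylation and self-condensation.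

**Step 5**
Reactants: 9 (2R,3S,4R)-7-(benzyloxy)-2-[3,4-bis(benzyloxy)phenyl]-4-(2,4-dihydroxy-3-methoxyphenyl)-3,4-dihydro-2H-chromen-3-ol
Product: 10 (2R,3S,4R)-2-(3,4-dihydroxyphenyl)-4-(2,4-dihydroxy-3-methoxyphenyl)-3,4-dihydro-2H-chromene-3,7-diol (CNP0124388.1)
Conditions: H2 (1 atm), Pd(OH)2/C (20 wt%), THF/MeOH 1:1, 25 °C
Reagents that add atoms: none
Why: Heterogeneous catalytic hydrogenolysis of the three benzyl aryl ethers under neutral conditions, which leaves the aryl methyl ether, the C3 carbinol and the three non-epimerisable stereocentres untouched.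

## Compound list

1 | 1-[4-(benzyloxy)-2-hydroxyphenyl]ethan-1-one | CC(=O)c1ccc(OCc2ccccc2)cc1O | starting material
2 | 3,4-bis(benzyloxy)benzaldehyde | O=Cc1ccc(OCc2ccccc2)c(OCc2ccccc2)c1 | starting material
3 | (E)-1-[4-(benzyloxy)-2-hydroxyphenyl]-3-[3,4-bis(benzyloxy)phenyl]prop-2-en-1-one | O=C(/C=C/c1ccc(OCc2ccccc2)c(OCc2ccccc2)c1)c1ccc(OCc2ccccc2)cc1O | intermediate
4 | [4-(benzyloxy)-2-hydroxyphenyl]{(2R,3S)-3-[3,4-bis(benzyloxy)phenyl]oxiran-2-yl}methanone | O=C(c1ccc(OCc2ccccc2)cc1O)[C@@H]1O[C@H]1c1ccc(OCc2ccccc2)c(OCc2ccccc2)c1 | intermediate (not isolated)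
5 | (2R,3R)-7-(benzyloxy)-2-[3,4-bis(benzyloxy)phenyl]-3-hydroxy-2,3-dihydro-4H-chromen-4-one | O=C1c2ccc(OCc3ccccc3)cc2O[C@H](c2ccc(OCc3ccccc3)c(OCc3ccccc3)c2)[C@H]1O | intermediate
6 | (2R,3S,4R)-7-(benzyloxy)-2-[3,4-bis(benzyloxy)phenyl]-3,4-dihydro-2H-chromene-3,4-diol | O[C@@H]1c2ccc(OCc3ccccc3)cc2O[C@H](c2ccc(OCc3ccccc3)c(OCc3ccccc3)c2)[C@H]1O | intermediate
7 | 2-methoxybenzene-1,3-diol (2-methoxyresorcinol) | COc1c(O)cccc1O | starting material
8 | (2R,3S)-7-(benzyloxy)-2-[3,4-bis(benzyloxy)phenyl]-3-hydroxy-3,4-dihydro-2H-chromen-4-ylium (C4 benzylic cation) | [CH+]1c2ccc(OCc3ccccc3)cc2O[C@H](c2ccc(OCc3ccccc3)c(OCc3ccccc3)c2)[C@H]1O | intermediate (not isolated)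
9 | (2R,3S,4R)-7-(benzyloxy)-2-[3,4-bis(benzyloxy)phenyl]-4-(2,4-dihydroxy-3-methoxyphenyl)-3,4-dihydro-2H-chromen-3-ol | COc1c(O)ccc([C@@H]2c3ccc(OCc4ccccc4)cc3O[C@H](c3ccc(OCc4ccccc4)c(OCc4ccccc4)c3)[C@H]2O)c1O | intermediate
10 | (2R,3S,4R)-2-(3,4-dihydroxyphenyl)-4-(2,4-dihydroxy-3-methoxyphenyl)-3,4-dihydro-2H-chromene-3,7-diol | COc1c(O)ccc([C@@H]2c3ccc(O)cc3O[C@H](c3ccc(O)c(O)c3)[C@H]2O)c1O | target

## Step count and risks

Total steps: 5. Longest linear sequence: 5 (1 or 2 → 3 → 5 → 6 → 9 → 10).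

**Step 2 (the proposed new reaction).** The risks are: low induction with the chelating free phenol; scandium-promoted aroyl migration of the epoxide; competing oxa-Michael closure to the flavanone; and over-oxidation. The enantiomeric purity of 5 can be raised by recrystallisation. The fallback uses known chemistry, sets out from 1 and 2, and returns to the route at 5 (through 4). Compound 1 is protected with MOMCl/iPr2NEt in CH2Cl2 to give 1-[4-(benzyloxy)-2-(methoxymethoxy)phenyl]ethan-1-one F1. Claisen–Schmidt condensation of this with 2 (KOH 0.3 equiv, EtOH/THF) gives (E)-1-[4-(benzyloxy)-2-(methoxymethoxy)phenyl]-3-[3,4-bis(benzyloxy)phenyl]prop-2-en-1-one F2. Juliá–Colonna epoxidation (poly-L-leucine, urea–H2O2, DBU, THF, 25 °C) then gives [4-(benzyloxy)-2-(methoxymethoxy)phenyl]{(2R,3S)-3-[3,4-bis(benzyloxy)phenyl]oxiran-2-yl}methanone F3. Finally HCl/MeOH at 50 °C removes the MOM group, releasing 4, which cyclises in the same pot to 5. This costs two extra steps.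

**Step 4 (Friedel–Crafts at C4).** The risks are an eroded trans:cis ratio at C4 in this 5-deoxy series, double alkylation of the resorcinol ring, and self-condensation of 6. The fallback enforces the trans outcome by neighbouring-group participation; it sets out from 6 and returns at 9. Acetylation (Ac2O, pyridine, DMAP cat.) gives (2R,3R,4R)-7-(benzyloxy)-2-[3,4-bis(benzyloxy)phenyl]-3,4-dihydro-2H-chromene-3,4-diyl diacetate F4. Ionisation of the 4-acetate with BF3·OEt2 (20 mol%) in CH2Cl2/MeCN at −40 °C in the presence of 7 lets the 3-acetate bridge the upper face of C4 as an acyloxonium ion, so 7 can only enter trans. This gives (2R,3S,4R)-7-(benzyloxy)-2-[3,4-bis(benzyloxy)phenyl]-4-(2,4-dihydroxy-3-methoxyphenyl)-3,4-dihydro-2H-chromen-3-yl acetate F5. Methanolysis (K2CO3 cat., MeOH, 25 °C) then gives 9.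

**Step 5 (global hydrogenolysis).** The risks are incomplete debenzylation, reductive opening of the benzylic C2–O1 bond in the electron-rich 4-arylflavan, and an air-sensitive pentaphenol that is hard to purify from partly benzylated material. The fallback moves the deprotection to an earlier, well-precedented stage and finishes protecting-group-free; it sets out from 5 and returns at 10. Hydrogenolysis of 5 (H2, Pd/C, EtOAc/MeOH) gives (2R,3R)-2-(3,4-dihydroxyphenyl)-3,7-dihydroxy-2,3-dihydro-4H-chromen-4-one F6. NaBH4 in EtOH at 0 °C gives (2R,3S,4R)-2-(3,4-dihydroxyphenyl)-3,4-dihydro-2H-chromene-3,4,7-triol F7. Condensation of this with excess 7 in 0.1 M aqueous HCl at 25 °C (the classical flavan-3,4-diol/phenol coupling) gives 10 directly.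

## Further compounds

F1 | step 2 | 1-[4-(benzyloxy)-2-(methoxymethoxy)phenyl]ethan-1-one | CC(=O)c1ccc(OCc2ccccc2)cc1OCOC
F2 | step 2 | (E)-1-[4-(benzyloxy)-2-(methoxymethoxy)phenyl]-3-[3,4-bis(benzyloxy)phenyl]prop-2-en-1-one | O=C(/C=C/c1ccc(OCc2ccccc2)c(OCc2ccccc2)c1)c1ccc(OCc2ccccc2)cc1OCOC
F3 | step 2 | [4-(benzyloxy)-2-(methoxymethoxy)phenyl]{(2R,3S)-3-[3,4-bis(benzyloxy)phenyl]oxiran-2-yl}methanone | O=C(c1ccc(OCc2ccccc2)cc1OCOC)[C@@H]1O[C@H]1c1ccc(OCc2ccccc2)c(OCc2ccccc2)c1
F4 | step 4 | (2R,3R,4R)-7-(benzyloxy)-2-[3,4-bis(benzyloxy)phenyl]-3,4-dihydro-2H-chromene-3,4-diyl diacetate | CC(=O)O[C@@H]1c2ccc(OCc3ccccc3)cc2O[C@H](c2ccc(OCc3ccccc3)c(OCc3ccccc3)c2)[C@H]1OC(C)=O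
F5 | step 4 | (2R,3S,4R)-7-(benzyloxy)-2-[3,4-bis(benzyloxy)phenyl]-4-(2,4-dihydroxy-3-methoxyphenyl)-3,4-dihydro-2H-chromen-3-yl acetate | COc1c(O)ccc([C@@H]2c3ccc(OCc4ccccc4)cc3O[C@H](c3ccc(OCc4ccccc4)c(OCc4ccccc4)c3)[C@H]2OC(C)=O)c1O
F6 | step 5 | (2R,3R)-2-(3,4-dihydroxyphenyl)-3,7-dihydroxy-2,3-dihydro-4H-chromen-4-one | O=C1c2ccc(O)cc2O[C@H](c2ccc(O)c(O)c2)[C@H]1O
F7 | step 5 | (2R,3S,4R)-2-(3,4-dihydroxyphenyl)-3,4-dihydro-2H-chromene-3,4,7-triol | O[C@@H]1c2ccc(O)cc2O[C@H](c2ccc(O)c(O)c2)[C@H]1O
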